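Everything rests on taking ring A of the chromone apart. C8, which carries piperidine C4′, lies between the oxygenated carbons C7 and C8a, and the third oxygen sits at C5, para to C8: a 2-alkylphloroglucinol. A Danheiser benzannulation of a silyl ynol ether with 3-ethoxycyclobutenone makes bonds C8–C8a and C6–C7 and closes ring A. It delivers the three oxygens already differentiated as free OH (future O1), OTIPS (C7) and OEt (C5), all in one neutral thermal operation. The precursor is an N-Boc piperidine with the cis C3′ (silyloxy) and C4′ stereocentres in place and a triisopropylsilyloxyethynyl group on C4′. Pyrone annulation and veratroylation of rohitukine finish the synthesis.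

Key step: step 4

Remark: primed locants refer to the piperidine ring and unprimed ones to the chromone; a ketoreductase of the required selectivity is assumed to be obtainable from a commercial screening panel.

Step 1
Reactants: 1 ethyl 1-(tert-butoxycarbonyl)-3-oxopiperidine-4-carboxylate (racemic, largely enolised)
Product: 2 1-tert-butyl 4-ethyl (3S,4S)-3-hydroxypiperidine-1,4-dicarboxylate (cis)
Conditions: ketoreductase (anti-Prelog, screened for the cis-(3S,4S) alcohol), NADP+ (cat.), i-PrOH, KH2PO4/K2HPO4 buffer pH 7, 30 °C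
Reagents that add atoms: none
Why: Enzymatic dynamic kinetic resolution of an α-substituted β-keto ester: C4′ racemises through the enol at neutral pH while the enzyme accepts only the (4S)-ketone and delivers hydride to one carbonyl face, so its pocket sets both stereocentres (3S,4S, cis); the facial preference must be opposite to that of baker's yeast-type (Prelog) reductases, which lead to the (3R,4R) antipode, and Ru/diphosphine hydrogenation is avoided because it favours trans products with cyclic keto esters.

Step 2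
Reactants: 2 1-tert-butyl 4-ethyl (3S,4S)-3-hydroxypiperidine-1,4-dicarboxylate; 3 tert-butyldimethylsilyl chloride
Product: 4 1-tert-butyl 4-ethyl (3S,4S)-3-[(tert-butyldimethylsilyl)oxy]piperidine-1,4-dicarboxylate
Conditions: TBSCl, imidazole, DMF, rt
Reagents that add atoms: tert-butyldimethylsilyl chloride (3), CC(C)(C)[Si](C)(C)Cl
Why: Imidazole-promoted O-silylation touches no stereocentre and is preferred to a Williamson benzylation, whose alkoxide conditions invite retro-aldol cleavage, C4′ epimerisation or β-elimination of a β-hydroxy ester, and to a benzyl ether as such, which excess alkyllithium in step 3 could push into a Wittig rearrangement.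

Step 3
Reactants: 4 1-tert-butyl 4-ethyl (3S,4S)-3-[(tert-butyldimethylsilyl)oxy]piperidine-1,4-dicarboxylate; 5 dibromomethane; 6 triisopropylsilyl trifluoromethanesulfonate
Product: 8 tert-butyl (3S,4R)-3-[(tert-butyldimethylsilyl)oxy]-4-{[(triisopropylsilyl)oxy]ethynyl}piperidine-1-carboxylate, via lithium ynolate 7 (not isolated)
Conditions: CH2Br2, lithium 2,2,6,6-tetramethylpiperidide, THF, −78 °C, then 4; LiN(SiMe3)2, −78 °C; n-BuLi, −78 °C → rt; TIPSOTf, −78 → 0 °C
Reagents that add atoms: dibromomethane (5), BrCBr; triisopropylsilyl trifluoromethanesulfonate (6), CC(C)[Si](OS(=O)(=O)C(F)(F)F)(C(C)C)C(C)C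
Why: Kowalski ester-to-ynolate homologation: LiCHBr2 should add to the ester at −78 °C faster than the hindered amide bases enolise it, the derived dibromo enolate undergoes Br/Li exchange and a carbenoid 1,2-shift of C4′ with retention of configuration, and the bulky silyl triflate traps ynolate 7 on oxygen rather than on carbon.

Step 4
Reactants: 8 tert-butyl (3S,4R)-3-[(tert-butyldimethylsilyl)oxy]-4-{[(triisopropylsilyl)oxy]ethynyl}piperidine-1-carboxylate; 9 3-ethoxycyclobut-2-en-1-one
Product: 14 tert-butyl (3S,4R)-3-[(tert-butyldimethylsilyl)oxy]-4-[4-ethoxy-2-hydroxy-6-(triisopropylsilyloxy)phenyl]piperidine-1-carboxylate, via vinylketene 10 (not isolated), via 4-vinylcyclobutenone 11 (not isolated), via dienylketene 12 (not isolated), via cyclohexadienone 13 (not isolated)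
Conditions: 9 (1.5 equiv, slow addition), PhMe, 80 °C then 110 °C, sealed vessel
Reagents that add atoms: 3-ethoxycyclobut-2-en-1-one (9), CCOC1=CC(=O)C1
Why: Thermal 4π electrocyclic opening of 9 gives vinylketene 10, whose carbonyl carbon is attacked by the nucleophilic, piperidine-bearing alkyne carbon of 8 in a [2+2] cycloaddition to give 11, and a second 4π opening gives dienylketene 12, which cyclises to 13 and tautomerises to phenol 14. This is the Danheiser benzannulation, whose closest relatives are the reactions of 3-alkylcyclobutenones with triisopropylsilyl ynol ethers carrying secondary alkyl groups, which give 2-alkylresorcinol monosilyl ethers; the one new variable is the 3-ethoxy donor, which becomes the third ring oxygen. Ring A closes by a thermal disrotatory 6π electrocyclisation of 12 that re-forms the C4a–C8a bond broken when 9 opened, so the net new bonds are C8–C8a and C6–C7. No stereocentre is created, the transient one in 11 is erased, and C3′ and C4′ are spectators because the medium is neutral and C4′–H is not activated. The step needs regioselectivity, which the matched polarisation of the ynol ether (nucleophilic β-carbon) and the ketene (electrophilic central carbon) secures by placing the piperidine between OH and OTIPS with OEt para to it; slow addition of 9 and the crowding of the new phenol hold back its O-acylation by 10.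

Step 5
Reactants: 14 tert-butyl (3S,4R)-3-[(tert-butyldimethylsilyl)oxy]-4-[4-ethoxy-2-hydroxy-6-(triisopropylsilyloxy)phenyl]piperidine-1-carboxylate
Product: 16 (3S,4R)-4-[4-ethoxy-2-hydroxy-6-(triisopropylsilyloxy)phenyl]-1-methylpiperidin-3-ol, via N-methyl TBS ether 15 (not isolated)
Conditions: LiAlH4, THF, reflux; Na2SO4·10H2O, filter; then 3 M aq HCl–MeOH, 40 °C
Reagents that add atoms: none
Why: Hydride reduction of the carbamate turns the Boc carbonyl carbon into the N-methyl group and avoids an acidic Boc cleavage whose tert-butyl cation would alkylate the electron-rich arene, and dilute acid then removes the alkyl TBS ether selectively because aryl silyl ethers, here a hindered OTIPS, are far more acid-stable.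

Step 6
Reactants: 16 (3S,4R)-4-[4-ethoxy-2-hydroxy-6-(triisopropylsilyloxy)phenyl]-1-methylpiperidin-3-ol; 17 acetic anhydride
Product: 18 (3S,4R)-4-[3-acetyl-4-ethoxy-2-hydroxy-6-(triisopropylsilyloxy)phenyl]-1-methylpiperidin-3-yl acetate
Conditions: Ac2O, BF3·OEt2, CH2Cl2, 0 °C → rt; aq Na2CO3
Reagents that add atoms: acetic anhydride (17), CC(=O)OC(C)=O
Why: BF3-promoted O-acetylation and Fries-type Friedel–Crafts acylation, well precedented on 4-(trialkoxyphenyl)-1-methylpiperidin-3-ols: the amine is masked as its BF3 adduct, the alcohol is acetylated, and the acetyl group settles ortho to the free phenol as a BF2 chelate that also shields OEt from dealkylation, the other open position being screened by OTIPS (acylation there or premature silyl loss would still converge on 21, since the two oxygens flanking C8 become interchangeable once unmasked).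

Step 7
Reactants: 18 (3S,4R)-4-[3-acetyl-4-ethoxy-2-hydroxy-6-(triisopropylsilyloxy)phenyl]-1-methylpiperidin-3-yl acetate; 19 ethyl acetate
Product: 21 5-ethoxy-7-hydroxy-8-[(3S,4R)-3-hydroxy-1-methylpiperidin-4-yl]-2-methyl-4H-chromen-4-one (5-O-ethylrohitukine), via 1,3-diketone 20 (not isolated)
Conditions: NaH, EtOAc–THF, reflux; MeOH, 0 °C → rt; conc. HCl, 50 °C
Reagents that add atoms: ethyl acetate (19), CCOC(C)=O
Why: Crossed Claisen condensation of the acetophenone enolate with ethyl acetate followed by acid cyclodehydration, the classical 2-methylchromone synthesis: only the C8a phenol can close the pyrone because the C5 oxygen is still ethylated, which excludes the 6-piperidinyl isomer, while methoxide and methanolic HCl strip the acetate and the base-labile aryl silyl ether para to the acyl group.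

Step 8
Reactants: 21 5-ethoxy-7-hydroxy-8-[(3S,4R)-3-hydroxy-1-methylpiperidin-4-yl]-2-methyl-4H-chromen-4-one
Product: 22 rohitukine, 5,7-dihydroxy-8-[(3S,4R)-3-hydroxy-1-methylpiperidin-4-yl]-2-methyl-4H-chromen-4-one
Conditions: BBr3 (5 equiv), CH2Cl2, −78 °C → rt; H2O
Reagents that add atoms: none
Why: Chelation-assisted ether cleavage: boron bridges the C4 carbonyl and the peri C5 oxygen so that bromide removes the ethyl group at or below room temperature, which is too mild for a Wessely–Moser ring opening and reclosure or for substitution at C3′, whose neighbouring nitrogen is tied up as its boron adduct.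

Step 9
Reactants: 22 rohitukine; 23 3,4-dimethoxybenzoyl chloride (veratroyl chloride)
Product: 25 chrotacumine D, (3S,4R)-4-(5,7-dihydroxy-2-methyl-4-oxo-4H-chromen-8-yl)-1-methylpiperidin-3-yl 3,4-dimethoxybenzoate, via 3′,7-bis-veratrate 24 (not isolated)
Conditions: 23 (2.5 equiv), pyridine, DMAP (cat.), 0 °C → rt; extractive wash, evaporate; K2CO3 (cat.), MeOH, 0 °C
Reagents that add atoms: 3,4-dimethoxybenzoyl chloride (23), COc1ccc(C(=O)Cl)cc1OC
Why: DMAP-catalysed aroylation followed by chemoselective transesterification: the acidic C7 phenol and the C3′ alcohol are esterified with retention at C3′ (the chelated C5 OH reacts slowest), and brief base-catalysed methanolysis removes only the activated aryl ester with its good phenoxide leaving group, leaving the hindered, electron-rich secondary veratrate.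

Compound list
1 | ethyl 1-(tert-butoxycarbonyl)-3-oxopiperidine-4-carboxylate | CCOC(=O)C1CCN(CC1=O)C(=O)OC(C)(C)C | starting material
2 | 1-tert-butyl 4-ethyl (3S,4S)-3-hydroxypiperidine-1,4-dicarboxylate | O[C@@H]1CN(C(=O)OC(C)(C)C)CC[C@@H]1C(=O)OCC | intermediate
3 | tert-butyldimethylsilyl chloride | CC(C)(C)[Si](C)(C)Cl | starting material
4 | 1-tert-butyl 4-ethyl (3S,4S)-3-[(tert-butyldimethylsilyl)oxy]piperidine-1,4-dicarboxylate | CC(C)(C)[Si](C)(C)O[C@@H]1CN(C(=O)OC(C)(C)C)CC[C@@H]1C(=O)OCC | intermediate
5 | dibromomethane | BrCBr | starting material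
6 | triisopropylsilyl trifluoromethanesulfonate | CC(C)[Si](OS(=O)(=O)C(F)(F)F)(C(C)C)C(C)C | starting material
7 | lithium ynolate, lithium 2-[(3S,4R)-1-Boc-3-(TBSO)piperidin-4-yl]ethynolate | CC(C)(C)[Si](C)(C)O[C@@H]1CN(C(=O)OC(C)(C)C)CC[C@@H]1C#C[O-].[Li+] | intermediate
8 | tert-butyl (3S,4R)-3-[(tert-butyldimethylsilyl)oxy]-4-{[(triisopropylsilyl)oxy]ethynyl}piperidine-1-carboxylate | CC(C)(C)[Si](C)(C)O[C@@H]1CN(C(=O)OC(C)(C)C)CC[C@@H]1C#CO[Si](C(C)C)(C(C)C)C(C)C | intermediate
9 | 3-ethoxycyclobut-2-en-1-one | CCOC1=CC(=O)C1 | starting material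
10 | vinylketene, 3-ethoxybuta-1,3-dien-1-one | C=C(OCC)C=C=O | intermediate
11 | 4-vinylcyclobutenone, 4-(1-ethoxyvinyl)-2-(piperidin-4-yl)-3-(TIPSO)cyclobut-2-en-1-one (both epimers at the ring CH) | CC(C)(C)[Si](C)(C)O[C@@H]1CN(C(=O)OC(C)(C)C)CC[C@@H]1C2=C(O[Si](C(C)C)(C(C)C)C(C)C)C(C(=C)OCC)C2=O | intermediate
12 | dienylketene, 5-ethoxy-2-(piperidin-4-yl)-3-(TIPSO)hexa-1,3,5-trien-1-one (ketene and ethoxyvinyl groups cis) | CC(C)(C)[Si](C)(C)O[C@@H]1CN(C(=O)OC(C)(C)C)CC[C@@H]1C(=C=O)/C(O[Si](C(C)C)(C(C)C)C(C)C)=C\C(=C)OCC | intermediate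
13 | cyclohexadienone, 5-ethoxy-2-(piperidin-4-yl)-3-(TIPSO)cyclohexa-2,4-dien-1-one | CC(C)(C)[Si](C)(C)O[C@@H]1CN(C(=O)OC(C)(C)C)CC[C@@H]1C2=C(O[Si](C(C)C)(C(C)C)C(C)C)C=C(OCC)CC2=O | intermediate
14 | tert-butyl (3S,4R)-3-[(tert-butyldimethylsilyl)oxy]-4-[4-ethoxy-2-hydroxy-6-(triisopropylsilyloxy)phenyl]piperidine-1-carboxylate | CC(C)(C)[Si](C)(C)O[C@@H]1CN(C(=O)OC(C)(C)C)CC[C@@H]1c2c(O)cc(OCC)cc2O[Si](C(C)C)(C(C)C)C(C)C | intermediate
15 | 2-[(3S,4R)-3-[(tert-butyldimethylsilyl)oxy]-1-methylpiperidin-4-yl]-5-ethoxy-3-(triisopropylsilyloxy)phenol | CC(C)(C)[Si](C)(C)O[C@@H]1CN(C)CC[C@@H]1c2c(O)cc(OCC)cc2O[Si](C(C)C)(C(C)C)C(C)C | intermediate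
16 | (3S,4R)-4-[4-ethoxy-2-hydroxy-6-(triisopropylsilyloxy)phenyl]-1-methylpiperidin-3-ol | O[C@@H]1CN(C)CC[C@@H]1c2c(O)cc(OCC)cc2O[Si](C(C)C)(C(C)C)C(C)C | intermediate
17 | acetic anhydride | CC(=O)OC(C)=O | starting material
18 | (3S,4R)-4-[3-acetyl-4-ethoxy-2-hydroxy-6-(triisopropylsilyloxy)phenyl]-1-methylpiperidin-3-yl acetate | CC(=O)O[C@@H]1CN(C)CC[C@@H]1c2c(O)c(C(C)=O)c(OCC)cc2O[Si](C(C)C)(C(C)C)C(C)C | intermediate
19 | ethyl acetate | CCOC(C)=O | starting material
20 | 1-{6-ethoxy-2,4-dihydroxy-3-[(3S,4R)-3-hydroxy-1-methylpiperidin-4-yl]phenyl}butane-1,3-dione | O[C@@H]1CN(C)CC[C@@H]1c2c(O)c(C(=O)CC(C)=O)c(OCC)cc2O | intermediate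
21 | 5-ethoxy-7-hydroxy-8-[(3S,4R)-3-hydroxy-1-methylpiperidin-4-yl]-2-methyl-4H-chromen-4-one | O[C@@H]1CN(C)CC[C@@H]1c2c(O)cc(OCC)c3c(=O)cc(C)oc23 | intermediate
22 | rohitukine | O[C@@H]1CN(C)CC[C@@H]1c2c(O)cc(O)c3c(=O)cc(C)oc23 | intermediate
23 | 3,4-dimethoxybenzoyl chloride | COc1ccc(C(=O)Cl)cc1OC | starting material
24 | (3S,4R)-4-[7-(3,4-dimethoxybenzoyloxy)-5-hydroxy-2-methyl-4-oxo-4H-chromen-8-yl]-1-methylpiperidin-3-yl 3,4-dimethoxybenzoate | COc1ccc(C(=O)O[C@@H]2CN(C)CC[C@@H]2c2c(OC(=O)c4ccc(OC)c(OC)c4)cc(O)c3c(=O)cc(C)oc23)cc1OC | intermediate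
25 | chrotacumine D | COc1ccc(C(=O)O[C@@H]2CN(C)CC[C@@H]2c2c(O)cc(O)c3c(=O)cc(C)oc23)cc1OC | target

Total step count: 9. Longest linear sequence: 9 steps (from 1).

Steps most likely to fail

1. Step 4.
- **Failure mode:** The vinylogous-ester stabilisation of 9 may slow its ring opening. Thermal decay of the ynol ether, dimerisation of the electron-rich vinylketene or O-acylation of the new phenol could then outrun the [2+2] capture at the hindered alkyne. An aryl ester formed in that way would in any case be cleaved reductively in step 5.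
- **Fallback, from 8 back to 14:** The same vinylketene 10 is generated by a photochemical Wolff rearrangement instead of an electrocyclic opening, the diazo ketone variant of the benzannulation. 1-Ethoxyvinyllithium (ethyl vinyl ether, t-BuLi) is acetylated with N-methoxy-N-methylacetamide to 3-ethoxybut-3-en-2-one F1. Its enolate (LiN(SiMe3)2, −78 °C) is acylated with CF3CO2CH2CF3 to 5-ethoxy-1,1,1-trifluorohex-5-ene-2,4-dione F2. Detrifluoroacetylative diazo transfer (MsN3, Et3N, wet MeCN) then gives 1-diazo-3-ethoxybut-3-en-2-one F3. Irradiation of F3 in the presence of 8 at room temperature should feed 10 slowly into the cycloaddition, and subsequent warming to 80–110 °C takes 11, 12 and 13 through to 14.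

2. Step 3.
- **Failure mode:** Enolisation of the ester by the amide bases may compete with addition of LiCHBr2 and lead to β-elimination of the silyloxy group or epimerisation at C4′. Attack of excess alkyllithium on the carbamate is a lesser concern.
- **Fallback, from 4 back to 7 and hence 8:** The extra carbon is introduced at the aldehyde level and the oxygen by acetylide oxidation. i-Bu2AlH (CH2Cl2, −78 °C) reduces 4 to tert-butyl (3S,4S)-3-[(tert-butyldimethylsilyl)oxy]-4-formylpiperidine-1-carboxylate F4. Corey–Fuchs olefination (CBr4, PPh3, 2,6-lutidine, 0 °C) gives tert-butyl (3S,4R)-3-[(tert-butyldimethylsilyl)oxy]-4-(2,2-dibromoethenyl)piperidine-1-carboxylate F5. n-BuLi (2 equiv, −78 °C) converts this into the lithium acetylide F6. Oxidation of F6 with LiOOt-Bu (−78 → 0 °C) gives ynolate 7, which is silylated with 6 as in step 3.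

3. Step 1.
- **Failure mode:** No enzyme of the panel may combine the required carbonyl face with the required C4′ enantiomer, so that poor facial or cis/trans selectivity results.
- **Fallback, from 1 back to 2:** NaBH4 (EtOH, −20 °C) followed by chromatographic removal of the trans isomer gives the racemic cis hydroxy ester F7. Lipase-catalysed acylation (Burkholderia cepacia lipase, vinyl acetate, i-Pr2O) follows. By the Kazlauskas rule, with the ester-bearing C4′ as the large group, it should acetylate the (3S) alcohol to 1-tert-butyl 4-ethyl (3S,4S)-3-acetoxypiperidine-1,4-dicarboxylate F8. This is separated from the unreacted (3R,4R) alcohol and deacetylated by K2CO3-catalysed ethanolysis at 0 °C to 2.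

Further compounds
F1 | step 4 | 3-ethoxybut-3-en-2-one | C=C(OCC)C(C)=O
F2 | step 4 | 5-ethoxy-1,1,1-trifluorohex-5-ene-2,4-dione | C=C(OCC)C(=O)CC(=O)C(F)(F)F
F3 | step 4 | 1-diazo-3-ethoxybut-3-en-2-one | C=C(OCC)C(=O)C=[N+]=[N-]
F4 | step 3 | tert-butyl (3S,4S)-3-[(tert-butyldimethylsilyl)oxy]-4-formylpiperidine-1-carboxylate | CC(C)(C)[Si](C)(C)O[C@@H]1CN(C(=O)OC(C)(C)C)CC[C@@H]1C=O
F5 | step 3 | tert-butyl (3S,4R)-3-[(tert-butyldimethylsilyl)oxy]-4-(2,2-dibromoethenyl)piperidine-1-carboxylate | CC(C)(C)[Si](C)(C)O[C@@H]1CN(C(=O)OC(C)(C)C)CC[C@@H]1C=C(Br)Br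
F6 | step 3 | lithium acetylide of tert-butyl (3S,4R)-3-[(tert-butyldimethylsilyl)oxy]-4-ethynylpiperidine-1-carboxylate | CC(C)(C)[Si](C)(C)O[C@@H]1CN(C(=O)OC(C)(C)C)CC[C@@H]1C#C[Li]
F7 | step 1 | racemic cis 1-tert-butyl 4-ethyl 3-hydroxypiperidine-1,4-dicarboxylate | O[C@@H]1CN(C(=O)OC(C)(C)C)CC[C@@H]1C(=O)OCC.O[C@H]1CN(C(=O)OC(C)(C)C)CC[C@H]1C(=O)OCC
F8 | step 1 | 1-tert-butyl 4-ethyl (3S,4S)-3-acetoxypiperidine-1,4-dicarboxylate | CC(=O)O[C@@H]1CN(C(=O)OC(C)(C)C)CC[C@@H]1C(=O)OCC
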